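The constants were set for the occasion; the result is computed.

The decomposed reagent is the leftover to reckon first, for partner that ends there no longer reaches the target.

    starting material → open intermediate (k1 = 0.14 /s)
    solid substrate ⇌ starting material, rate k2*(cs2 - [starting material]) while solid is left; crystals form when [starting material] > cs2 (cs2 = 0.30 mM, k2 = 0.31 /s)
    2 open intermediate → homo product (k3 = 26 /M/s)
    open intermediate + second intermediate → target (k4 = 60 /M/s)
    partner → decomposed reagent (k5 = 0.14 /s)
    partner → second intermediate (k6 = 0.036 /s)

all flasks: solid substrate 0.50 mM; time 5.0 min
- south: partner 0.250 mM
- south-west: partner 0.400 mM
- north: partner 0.600 mM
- west: partner 1.00 mM
- south-east: partner 1.50 mM

* amount of target at the end, in percent of the solid substrate charged for south, south-west, north, west, south-east, in this order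
* how that number moves from the first to the last of them (falls, then rises / hardly changes / rises all the way / rises, then falls / falls all the way)

- percentages count the solid substrate that a species holds: one homo product counts as two
- two of one species on the left: rate k times its square, two consumed each time
- solid, in amounts per volume of the solution: solid substrate
- at the start none of the solid substrate is in solution
- "hardly changes" means that all values lie within two and a half points (for a concentration: within two and a half percent of the largest)
- run time (south): 5.0 min

Partner leaves by two first-order steps whose ratio holds whatever the charge, so a fixed 20.5% of it becomes second intermediate; call this φ, the branch share, the rate constant of the step to second intermediate over the sum of the two partner constants. Target takes one second intermediate each, so its ceiling in percent of the solid substrate is φ times the partner charge over the solid charge. In south-east that supply, 0.308 mM, is smaller than the 0.50 mM of solid substrate, but this compares charges, and open intermediate also goes to homo product, so the ceiling is an upper bound and names no limiting reagent for the row.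

Drawn for south, the target curve leaves zero flat, since neither of its two reactants is charged. In south, starting material freezes near 0.207 mM, where dissolving balances its opening, within a relaxation time of about 0.0370 min, and open intermediate is then fed at 1.74 mM/min. Since the solid first fills the solution to that level and then supplies this flow, it lasts about 0.206 min. Partner has a half-life of 0.0656 min by both exits, shorter than that life of the solid. The end of the solid is the knee. Beyond it, I take open intermediate as starting from the full charge and falling by the homo step, with a first half-life of 0.641 min. The capture number Θ, the target constant over twice the homo constant, times the logarithm of one plus run time over that half-life, is then 2.51. The level is the ceiling, 10.2% for south, and the factor one minus exp(−Θ) brings my figure to 9.37% at the end. The other ceilings are 16.4%, 24.5%, 40.9% and 61.5%, a straight rise with the charge.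

The forecast, holding that “the target is capped by that second-intermediate supply”, gives 9.2%, 14.7%, 21.8%, 34% and 46%, and says the row rises all the way; it stands below my ceilings and, in south, slightly below my figure.

The simulation gives 9.29%, 14.7%, 21.7%, 34.9% and 49.0%, so the row rises all the way. South reaches 90.8% of its ceiling after 5.00 min, with 0.00470 mM of second intermediate still in the flask. In south-east, the branch share of 1.50 mM gives 0.308 mM of second intermediate, and after 50.0 min the target, 0.265 mM, and the remaining second intermediate, 0.0420 mM, add up to 0.307 mM.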